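The runs are simulated on assumed constants; the scatter is artificial.

1. The spring run held left-handed product at 39.4% and then 39.7%, although 10.3% of left-handed substrate stood beside it at 10.0 d.

| flask | left-handed substrate | right-handed substrate | partner | precatalyst | remark | time |
|---|---|---|---|---|---|---|
| winter | 10 mM | 10 mM | 0.80 equiv | 0.34 mol% | run made earlier |  |
| dusk | 10 mM | 10 mM | 0.80 equiv | 0.75 mol% | run made earlier |  |
| spring | 20 mM | 20 mM | 0.80 equiv | 0.5 mol% | run made earlier |  |
| flask | 10 mM | 10 mM | 0.800 equiv | 0.5 mol% |  | 10 d |

| run | time / d | left-handed substrate / % | right-handed substrate / % | left-handed product / % |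
|---|---|---|---|---|
| winter | 1.67 | 30.2 | 50.2 | 20.4 |
| winter | 3.00 | 20.2 | 49.2 | 29.1 |
| winter | 5.00 | 15.3 | 49.1 | 34.0 |
| winter | 6.00 | 13.7 | 49.3 | 34.8 |
| winter | 8.00 | 14.2 | 48.6 | 37.1 |
| winter | 10.0 | 11.7 | 49.0 | 37.8 |
| dusk | 0.625 | 37.5 | 49.3 | 12.2 |
| dusk | 2.08 | 21.5 | 48.9 | 29.4 |
| dusk | 4.00 | 13.9 | 49.4 | 35.7 |
| dusk | 5.00 | 12.1 | 49.5 | 37.0 |
| dusk | 8.00 | 11.7 | 49.5 | 37.5 |
| dusk | 10.0 | 12.1 | 49.3 | 39.8 |
| spring | 0.833 | 25.1 | 49.8 | 25.1 |
| spring | 1.67 | 15.4 | 50.6 | 33.9 |
| spring | 3.00 | 12.0 | 49.2 | 37.8 |
| spring | 5.00 | 10.7 | 49.6 | 39.4 |
| spring | 10.0 | 10.3 | 49.9 | 39.7 |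

(standard deviation of a reading: 0.5 percentage points)

- catalyst is single-handed; left-handed substrate and right-handed substrate are mirror images of each other, charged as a racemate, each of them at the stated concentration
- candidate steps: precatalyst -> catalyst; 2 catalyst <-> resting dimer; partner + catalyst + right-handed substrate -> catalyst + right-handed product; partner + catalyst + left-handed substrate -> catalyst + left-handed product
- an excess is the difference of the two amounts in percent of their sum
- an excess is below zero if the other one leads

- part of the left-handed substrate and right-handed substrate charged together that has reacted at 10 d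
- excess of left-handed product over right-handed product in the product at 10 d
- excess of right-handed substrate over left-handed substrate among what is left of the two at 10 d

2. So compare two amounts, c partner and c left-handed substrate. Each left-handed product takes one of each. In this flask the ratio is 0.800 equiv, so c partner is the smaller: it is the limiting reagent.

3. Call the ceiling the smaller of the two charges, as a share of both substrates charged: 40.0% here.

4. This flask's loading lies between winter and dusk, whose last readings of left-handed product were 37.8% and 39.8%. My reckoning takes their mean, 38.8% left-handed product, which leaves 11.2% left-handed substrate. Right-handed substrate averages 49.1% in those last readings. That gives a conversion of 39.6% and an excess of right-handed substrate of 62.9%. I expect a high excess of left-handed product, but I give no number for it.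

5. The forecast says conversion 39.4%, excess of left-handed product 97.5% and excess of right-handed substrate 63.5%, on the ground that “the partner runs out”. Its conversion lies 0.20 percentage points below mine.

6. The flask gives conversion 39.2%, excess of left-handed product 96.1% and excess of right-handed substrate 62.0%.

    precatalyst → catalyst (k = 0.0440 h⁻¹)
    2 catalyst ⇌ resting dimer, settled at all times (K = 30000 M⁻¹)
    partner + catalyst + right-handed substrate → catalyst + right-handed product (k = 2400 M⁻² h⁻¹)
    partner + catalyst + left-handed substrate → catalyst + left-handed product (k = 2.30 × 10⁵ M⁻² h⁻¹)

This flask ends with 38.5% left-handed product, under its ceiling of 40.0%, and 2.0% of its partner charge remains, less than the 98% of its right-handed substrate charge. Now take the neighbour with 2.00 equiv of partner. Its ceiling is 50.0%, and left-handed substrate is now the smaller charge. That neighbour reaches 50.0% left-handed product, with 0% left-handed substrate and 44.5% of its partner charge remaining. It also holds 5.50% right-handed product, and its excess of left-handed product is 80.2%.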